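The balance of the substrate, the smaller charge beside 3.00 equiv of reagent, was my invariant: substrate, product and catalyst intermediate C together had to hold what was charged. At 10.0 min the three summed to 99.9% in Thursday's run and 101% in Monday's, each reading carrying 0.3 percentage points, and catalyst intermediate C stood at 0.3% or below. So I took the substrate at the end as the charge minus the product.

| flask | substrate | reagent | precatalyst | remark | time |
|---|---|---|---|---|---|
| Thursday's | 0.020 M | 3 equiv | 0.089 mol% | run made earlier |  |
| Monday's | 0.020 M | 3 equiv | 0.6 mol% | run made earlier |  |
| spring | 0.020 M | 3.00 equiv | 0.11 mol% |  | 20 min |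
| dusk | 0.020 M | 3.00 equiv | 0.28 mol% |  | 20 min |
| autumn | 0.020 M | 3.00 equiv | 0.69 mol% |  | 20 min |

| run | time / min | product / % | substrate / % | catalyst intermediate C / % |
|---|---|---|---|---|
| Thursday's | 0.833 | 0.4 | 99.5 | 0 |
| Thursday's | 2.50 | 0 | 100.2 | 0 |
| Thursday's | 5.00 | 0.3 | 99.9 | 0 |
| Thursday's | 8.00 | 0.1 | 99.5 | 0 |
| Thursday's | 10.0 | 0.6 | 99.3 | 0 |
| Monday's | 0.833 | 0.8 | 100.4 | 0.3 |
| Monday's | 1.50 | 0.4 | 99.4 | 0 |
| Monday's | 3.00 | 0.1 | 99.7 | 0.3 |
| Monday's | 5.00 | 1.7 | 98.7 | 0.2 |
| Monday's | 10.0 | 3.9 | 97.2 | 0.1 |

(each reading ± 0.3 percentage points)

- the earlier runs were read with a standard deviation of 0.3 points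

1. which of these there is most of at the end, counted by the substrate in it, spring (substrate / product / catalyst intermediate C)
2. which of these there is most of at the end, counted by the substrate in it, dusk (substrate / product / catalyst intermediate C)
3. which of these there is most of at the end, counted by the substrate in it, autumn (substrate / product / catalyst intermediate C)
4. final amount of the leader among these, as a percentage of the substrate charged, in spring
5. final amount of the leader among these, as a percentage of the substrate charged, in dusk
6. final amount of the leader among these, as a percentage of the substrate charged, in autumn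

I therefore counted product per precatalyst charged, the turnover number. Monday's run read 6.50 at 10.0 min, and Thursday's read 6.74, though its product reading was 0.6% against a scatter of 0.3 points. In Monday's run, product rose 2.29-fold from 5.00 min to 10.0 min, so I carried that reading over the next doubling of time and reckoned a turnover number at 20 min of 14.9. Autumn looks nearly like Monday's run, with the same substrate and reagent, but its loading is 1.15 times as large while its time gives the 2.29-fold step, so in my reckoning the step in time counted for more than the step in loading. My reckoning left substrate leading at 98.4% in spring, 95.8% in dusk and 89.7% in autumn.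

The forecast also chose substrate, substrate and substrate, at 97% (95% to 99%), 93% (87% to 96%) and 83% (68% to 90%), reading Monday's rise as a square of the time, “as expected for a catalyst that activates slowly”. In autumn my figure stood 6.7 points above it.

Substrate led with 98.4% in spring, 96.0% in dusk and 90.7% in autumn.

    2 reagent → homo dimer (k = 9.10 M⁻¹ min⁻¹)
    reagent + free catalyst → catalyst intermediate A (k = 2000 M⁻¹ min⁻¹)
    substrate + catalyst intermediate B ⇌ catalyst intermediate C (K = 22.0 M⁻¹, k = 17000 M⁻¹ min⁻¹)
    catalyst intermediate A → catalyst intermediate B (k = 1600 min⁻¹)
    precatalyst ⇌ free catalyst (K = 0.320, k = 0.0180 min⁻¹)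
    catalyst intermediate C → free catalyst + product (k = 52.0 min⁻¹)

At 20.0 min in autumn, 3.12% of the reagent's charge remained beside 0.0281 M of homo dimer. Autumn's turnover number came to 13.4 against my 14.9. In dusk, read at 80.0 min, the same count stood at 34.3, with 0.353% of the reagent's charge remaining.

(The data are simulated on assumed constants; scatter was added.)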